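A direct plan would acylate 2,4,6-trimethoxytoluene with butanoyl chloride, chloromethylate the last ring position and extend through dimethyl malonate to the benzylmalonyl dichloride A1.
It would then close ring B on A1 by double C-acylation of the bis-silyl dienol ether A2 of heptane-3,5-dione and cleave the three methyl ethers of the product A3 with BBr3.
Its weakest steps would be:
- the ring B closure, which would be unprecedented for a 2-substituted malonyl dichloride and would compete with O-closure to a 4-hydroxy-2-pyranone;
- the threefold ether cleavage, in which the acid-labile CH2 bridge between two electron-rich rings could be cleaved or scrambled;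
- the malonate saponification and acid chloride formation, which would add length without complexity and risk decarboxylation.

The route rests on making ring A from another ring. Ring A, whose C1 carries the butanoyl group and whose C5 carries the bridge between C4–OH and C6–OH, is the Claisen-folded form of a tetraketide; the O-closed isomer of that chain is a 4-hydroxy-6-(2-oxopentyl)-2-pyranone. This pyranone would be carried unprotected, joined through its C3 to the CH2 bridge and finished ring B, then isomerised in one operation (lactone opening, C1–C6 Claisen closure) into hexasubstituted ring A. No ring closure with a C/O choice remains, because the O-closed isomer is the substrate; no methyl ether is made or cleaved; no malonate is carried.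

Key step: step 7

Remark: compounds 1, 2, 4, 6, 7 and 10 are taken as catalogue compounds. The target is achiral and the only sp3 centres on the way (in 8 and 14) are enolisable, so no stereocentre has to be set.

Step 1
Reactants: 1 2-methylbenzene-1,3,5-triol; 2 propanoyl chloride
Product: 3 1-(2,4,6-trihydroxy-3-methylphenyl)propan-1-one
Conditions: 2 (1.05 equiv), AlCl3 (3.5 equiv), PhNO2/CH2Cl2, 0 → 50 °C; then ice, 1 M HCl
Reagents that add atoms: none
Why: Friedel–Crafts C-acylation of a phloroglucinol, in which the two free ring carbons of 1 are equivalent and the first acyl group, chelated to an ortho hydroxyl, deactivates the ring towards a second acylation.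

Step 2
Reactants: 3 1-(2,4,6-trihydroxy-3-methylphenyl)propan-1-one; 4 N,N,N',N'-tetramethylmethanediamine
Product: 5 1-[3-[(dimethylamino)methyl]-2,4,6-trihydroxy-5-methylphenyl]propan-1-one
Conditions: 4 (3 equiv), 1,4-dioxane, 0 °C → rt, 3 added slowly; volatiles evaporated
Reagents that add atoms: none
Why: Mannich aminomethylation, in which the acidic phenol protonates the aminal to an iminium ion that attacks the only free ring carbon of 3, while the excess of aminal should keep the product from alkylating unreacted 3.

Step 3
Reactants: 6 methyl 3-oxopentanoate; 7 N-methoxy-N-methylacetamide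
Product: 8 methyl 4-methyl-3,5-dioxohexanoate
Conditions: 6 (1.3 equiv), LiN(iPr)2 (2.7 equiv), THF, −78 → 0 °C; 7 (1.0 equiv), −78 → 0 °C; then 1 M HCl
Reagents that add atoms: none
Why: γ-Acylation of a β-keto ester dianion (Claisen-type condensation) with a Weinreb amide, whose chelated tetrahedral adduct holds until work-up so that no second addition occurs; the new CH(CH3) centre lies between two carbonyl groups, is enolised and needs no control.

Step 4
Reactants: 8 methyl 4-methyl-3,5-dioxohexanoate
Product: 9 4-hydroxy-5,6-dimethyl-2H-pyran-2-one
Conditions: DBU (1.0 equiv), toluene, 90 °C; then 1 M HCl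
Reagents that add atoms: none
Why: Base-mediated lactonisation of a 3,5-dioxo ester, in which the enol oxygen at C5 attacks the ester carbonyl through a six-membered transition state and methanol is lost to give the 4-hydroxy-2-pyranone.

Step 5
Reactants: 9 4-hydroxy-5,6-dimethyl-2H-pyran-2-one; 10 methyl butanoate
Product: 11 4-hydroxy-5-methyl-6-(2-oxopentyl)-2H-pyran-2-one
Conditions: LiN(iPr)2 (3.3 equiv), THF, −78 → −20 °C; 10 (1.1 equiv), −78 → 0 °C; then 1 M HCl
Reagents that add atoms: none
Why: Claisen acylation of the pyranone dianion, in which the 4-oxide shields the ring and the carbanion at the 6-methyl group (the vinylogous γ position; the 5-methyl group is not conjugated) attacks the ester, the third equivalent of base taking up the more acidic product.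

Step 6
Reactants: 5 1-[3-[(dimethylamino)methyl]-2,4,6-trihydroxy-5-methylphenyl]propan-1-one; 11 4-hydroxy-5-methyl-6-(2-oxopentyl)-2H-pyran-2-one
Product: 13 4-hydroxy-5-methyl-6-(2-oxopentyl)-3-[(2,4,6-trihydroxy-3-methyl-5-propanoylphenyl)methyl]-2H-pyran-2-one, via ring B ortho-quinone methide 12 (not isolated)
Conditions: 11 (1.3 equiv), 1,4-dioxane, 90 °C, N2 stream
Reagents that add atoms: none
Why: Thermal retro-Mannich loss of dimethylamine from 5 gives the ortho-quinone methide 12, which takes up C3 of 11 in a Michael addition, this carbon of the acidic 4-hydroxypyranone enol being by far the most nucleophilic site of 11 under nearly neutral conditions and rearomatisation of ring B being the driving force.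

Step 7
Reactants: 13 4-hydroxy-5-methyl-6-(2-oxopentyl)-3-[(2,4,6-trihydroxy-3-methyl-5-propanoylphenyl)methyl]-2H-pyran-2-one
Product: 15 1-[2,4,6-trihydroxy-3-methyl-5-[(2,4,6-trihydroxy-3-methyl-5-propanoylphenyl)methyl]phenyl]butan-1-one, via open-chain triketo methyl ester 14 (not isolated)
Conditions: Mg(OMe)2 (8 equiv), MeOH, 60 °C, Ar; then 1 M HCl, 0 °C
Reagents that add atoms: none
Why: Methoxide adds to the lactone carbonyl (C2 of the pyranone) and opens the ring to the magnesium-chelated triketo ester 14, whose C6 methylene, flanked by two ketone groups, attacks the ester carbonyl in a Claisen (Dieckmann-type) condensation; methoxide leaves and the cyclohexane-1,3,5-trione tautomerises to the triol. The closest known reaction type is the magnesium methoxide-induced conversion of 6-(2-oxoalkyl)-4-hydroxy-2-pyranones into acylphloroglucinols. Ring A closes as a six-membered carbocycle in a 6-(enolexo)-exo-trig C-acylation that forms its C1–C6 bond (C1 carries the butanoyl group, C6 is the former lactone carbonyl). No stereocentre is created, since the two sp3 centres of 14 disappear on aromatisation. The selectivity needed is Claisen closure and not aldol closure of the ester α-carbon onto the C7 ketone: that α-carbon carries the bridge, so an aldol adduct could not aromatise and should revert, while chelation by magnesium holds the polycarbonyl chain folded and the aromatic triol is the sink. The bridge must also stay in place, which the moderate temperature and the use of magnesium phenoxides in place of free alkali phenoxides should secure.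

Compound list
1 | 2-methylbenzene-1,3,5-triol | Cc1c(O)cc(O)cc1O | starting material
2 | propanoyl chloride | CCC(=O)Cl | starting material
3 | 1-(2,4,6-trihydroxy-3-methylphenyl)propan-1-one | CCC(=O)c1c(O)cc(O)c(C)c1O | intermediate
4 | N,N,N',N'-tetramethylmethanediamine | CN(C)CN(C)C | starting material
5 | 1-[3-[(dimethylamino)methyl]-2,4,6-trihydroxy-5-methylphenyl]propan-1-one | CCC(=O)c1c(O)c(C)c(O)c(CN(C)C)c1O | intermediate
6 | methyl 3-oxopentanoate | CCC(=O)CC(=O)OC | starting material
7 | N-methoxy-N-methylacetamide | CC(=O)N(C)OC | starting material
8 | methyl 4-methyl-3,5-dioxohexanoate (keto form drawn; C4 racemic and enolisable) | CC(=O)C(C)C(=O)CC(=O)OC | intermediate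
9 | 4-hydroxy-5,6-dimethyl-2H-pyran-2-one | CC1=C(C)C(O)=CC(=O)O1 | intermediate
10 | methyl butanoate | CCCC(=O)OC | starting material
11 | 4-hydroxy-5-methyl-6-(2-oxopentyl)-2H-pyran-2-one | CCCC(=O)CC1=C(C)C(O)=CC(=O)O1 | intermediate
12 | 3,5-dihydroxy-4-methyl-6-methylidene-2-propanoylcyclohexa-2,4-dien-1-one (ortho-quinone methide of ring B; one tautomer drawn) | C=C1C(=O)C(C(=O)CC)=C(O)C(C)=C1O | intermediate (not isolated)
13 | 4-hydroxy-5-methyl-6-(2-oxopentyl)-3-[(2,4,6-trihydroxy-3-methyl-5-propanoylphenyl)methyl]-2H-pyran-2-one | CCCC(=O)CC1=C(C)C(O)=C(Cc2c(O)c(C)c(O)c(C(=O)CC)c2O)C(=O)O1 | intermediate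
14 | methyl 4-methyl-3,5,7-trioxo-2-[(2,4,6-trihydroxy-3-methyl-5-propanoylphenyl)methyl]decanoate (formed as its magnesium enolate chelate; keto form drawn; the two sp3 centres are undefined and vanish on aromatisation) | CCCC(=O)CC(=O)C(C)C(=O)C(Cc1c(O)c(C)c(O)c(C(=O)CC)c1O)C(=O)OC | intermediate (not isolated)
15 | 1-[2,4,6-trihydroxy-3-methyl-5-[(2,4,6-trihydroxy-3-methyl-5-propanoylphenyl)methyl]phenyl]butan-1-one (achiral) | CCCC(=O)c1c(O)c(C)c(O)c(Cc2c(O)c(C)c(O)c(C(=O)CC)c2O)c1O | target

Total step count: 7. Longest linear sequence: 5 steps (steps 3, 4, 5, 6 and 7, from methyl 3-oxopentanoate).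

Steps most likely to fail

Step 7. The halves could exchange across the CH2 bridge by retro-Michael cleavage and recombination under base, the polycarbonyl chain could be cut by retro-Claisen methanolysis, or closure at the hindered ester could be slow. The fallback would give up the ring transformation and set out from 1 and 5: Friedel–Crafts acylation of 1 with butanoyl chloride and AlCl3 would give 1-(2,4,6-trihydroxy-3-methylphenyl)butan-1-one F1, and heating F1 with the Mannich base 5 in 1,4-dioxane would release the quinone methide 12, which would alkylate the one free ring carbon of F1 and so come back to the route at 15.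

Step 6. The Mannich base 5 could condense with itself through 12 to a symmetrical dimer, or 11 could react through its side-chain methylene or be alkylated twice. The fallback would exchange the roles of the partners and set out from 11 and 3. Aminomethylation of 11 at C3 with dimethylmethylideneammonium iodide in MeCN would give 3-[(dimethylamino)methyl]-4-hydroxy-5-methyl-6-(2-oxopentyl)-2H-pyran-2-one F2. On warming with 3, F2 would lose dimethylamine to 5-methyl-3-methylidene-6-(2-oxopentyl)pyran-2,4-dione F3, which the free ring carbon of 3 would trap, coming back to the route at 13.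

Step 5. Dianion formation could be incomplete, the more acidic product could quench the carbanion, or the ester could acylate on oxygen. The fallback would replace the acylation by an aldol addition and an oxidation and set out from 9: its dianion (LiN(iPr)2, 2.2 equiv, THF, −78 °C) would add to butanal to give racemic 4-hydroxy-6-(2-hydroxypentyl)-5-methyl-2H-pyran-2-one F4, and oxidation of the secondary alcohol of F4 with CrO3/H2SO4 in acetone at 0 °C would come back to the route at 11.

Further compounds
F1 | step 7 | 1-(2,4,6-trihydroxy-3-methylphenyl)butan-1-one | CCCC(=O)c1c(O)cc(O)c(C)c1O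
F2 | step 6 | 3-[(dimethylamino)methyl]-4-hydroxy-5-methyl-6-(2-oxopentyl)-2H-pyran-2-one | CCCC(=O)CC1=C(C)C(O)=C(CN(C)C)C(=O)O1
F3 | step 6 | 5-methyl-3-methylidene-6-(2-oxopentyl)pyran-2,4-dione | CCCC(=O)CC1=C(C)C(=O)C(=C)C(=O)O1
F4 | step 5 | 4-hydroxy-6-(2-hydroxypentyl)-5-methyl-2H-pyran-2-one (racemic) | CCCC(O)CC1=C(C)C(O)=CC(=O)O1
A1 | direct plan | 2-[(3-butanoyl-2,4,6-trimethoxy-5-methylphenyl)methyl]propanedioyl dichloride | CCCC(=O)c1c(OC)c(C)c(OC)c(CC(C(=O)Cl)C(=O)Cl)c1OC
A2 | direct plan | 3,5-bis(trimethylsilyloxy)hepta-2,4-diene (2Z,4Z drawn; mixture of double-bond isomers) | C/C=C(\O[Si](C)(C)C)/C=C(/CC)O[Si](C)(C)C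
A3 | direct plan | 1-[2,4,6-trimethoxy-3-methyl-5-[(2,4,6-trihydroxy-3-methyl-5-propanoylphenyl)methyl]phenyl]butan-1-one | CCCC(=O)c1c(OC)c(C)c(OC)c(Cc2c(O)c(C)c(O)c(C(=O)CC)c2O)c1OC
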